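Ring B (C5–C10) of this ent-labdane is treated as a Diels–Alder cyclohexene: C5=C6–C7=C8 is the diene, C9=C10 the dienophile and the C1–C4 chain of ring A the tether. An acyclic (2E,8E,10E)-trienoyl oxazolidinone, with C11 as the activating imide carbonyl and C17 as a silyloxymethyl group on the diene terminus, cyclises under Me2AlCl, forming C8–C9 and C5–C10, closing rings A and B and setting C5, C9 and quaternary C10 under auxiliary control. C11 then serves to attach C12–C16 (methylenation, B-alkyl Suzuki coupling); oxidation at C17 moves the C6=C7 olefin to C7=C8 before the final reduction.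

Key step: step 8

Remark: atoms are numbered as in labdane (C17 = hydroxymethyl carbon on C8, C20 = angular methyl, C11–C16 = side chain); the target is (5R,9S,10R,13E), i.e. ent-labdane series, and the acyl chain is read as 30-hydroxytriacontanoyl (29 CH2 groups). TBS = tert-butyldimethylsilyl. Compounds 1, 3, 8, 9, 21 and 24 are taken as catalogue chemicals.

Step 1
Reactants: 1 but-2-ynoic acid
Product: 2 (2E)-3-iodobut-2-enoic acid
Conditions: 57% aq. HI, 110 °C, sealed vessel; recrystallisation
Reagents that add atoms: hydroiodic acid, I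
Why: Hydroiodination of the ynoic acid gives the anti-adduct first, and reversible HI addition–elimination at 110 °C should equilibrate it to the more stable (E)-acid (iodine trans to CO2H), the geometry needed for both trisubstituted olefins.

Step 2
Reactants: 2 (2E)-3-iodobut-2-enoic acid; 3 (4R)-4-benzyl-1,3-oxazolidin-2-one
Product: 5 (4R)-4-benzyl-3-[(2E)-3-iodobut-2-enoyl]-1,3-oxazolidin-2-one, via mixed pivalic anhydride 4 (not isolated)
Conditions: PivCl, Et3N, THF, −20 °C; then 3, LiCl, −20 °C → rt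
Reagents that add atoms: none
Why: The mixed pivalic anhydride is attacked at its less hindered carbonyl by the LiCl/Et3N-activated oxazolidinone (N-acylation), under conditions mild enough to preserve the (E)-iodoalkene.

Step 3
Reactants: 2 (2E)-3-iodobut-2-enoic acid
Product: 7 (2E)-3-iodobut-2-en-1-ol, via mixed isobutyl carbonic anhydride 6 (not isolated)
Conditions: i-BuOCOCl, N-methylmorpholine, THF, −15 °C; then NaBH4, H2O, 0 °C
Reagents that add atoms: none
Why: Activation as the mixed carbonic anhydride lets NaBH4 reduce the carboxyl group to the primary alcohol at 0 °C without reducing the C–I bond or changing the olefin geometry.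

Step 4
Reactants: 8 2,2-dimethylpent-4-enal; 9 triethyl (2E)-4-phosphonobut-2-enoate
Product: 10 ethyl (2E,4E)-6,6-dimethylnona-2,4,8-trienoate
Conditions: LiN(SiMe3)2, THF, −78 °C → rt
Reagents that add atoms: none
Why: Horner–Wadsworth–Emmons olefination of the non-enolisable neopentylic aldehyde with the vinylogous phosphonate anion should give the (2E,4E)-dienoate, the new C=C bond forming E as usual for stabilised phosphonates.

Step 5
Reactants: 10 ethyl (2E,4E)-6,6-dimethylnona-2,4,8-trienoate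
Product: 11 (2E,4E)-6,6-dimethylnona-2,4,8-trien-1-ol
Conditions: i-Bu2AlH, CH2Cl2, −78 °C; aq. potassium sodium tartrate
Reagents that add atoms: none
Why: i-Bu2AlH reduces the dienoate in 1,2-fashion to the dienol without touching the olefins.

Step 6
Reactants: 11 (2E,4E)-6,6-dimethylnona-2,4,8-trien-1-ol
Product: 12 tert-butyl{[(2E,4E)-6,6-dimethylnona-2,4,8-trien-1-yl]oxy}dimethylsilane
Conditions: TBSCl, imidazole, DMF, rt
Reagents that add atoms: tert-butyldimethylsilyl chloride, CC(C)(C)[Si](C)(C)Cl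
Why: Standard silylation of the primary alcohol; the silyl ether keeps the diene electron-rich and masks C17 until the end game.

Step 7
Reactants: 12 tert-butyl{[(2E,4E)-6,6-dimethylnona-2,4,8-trien-1-yl]oxy}dimethylsilane; 5 (4R)-4-benzyl-3-[(2E)-3-iodobut-2-enoyl]-1,3-oxazolidin-2-one
Product: 14 (4R)-4-benzyl-3-[(2E,8E,10E)-12-(TBS-oxy)-3,7,7-trimethyldodeca-2,8,10-trienoyl]-1,3-oxazolidin-2-one, via B-alkyl-9-BBN adduct 13 (not isolated)
Conditions: 9-BBN dimer, THF, rt; then 5, PdCl2(dppf), AsPh3, aq. K3PO4, DMF, rt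
Reagents that add atoms: none
Why: 9-BBN hydroborates the monosubstituted alkene anti-Markovnikov much faster than the internal conjugated diene, and the B-alkyl Suzuki–Miyaura coupling joins C1 to C10 with retention of the vinyl iodide geometry, giving the (E)-trisubstituted dienophile.

Step 8
Reactants: 14 (4R)-4-benzyl-3-[(2E,8E,10E)-12-(TBS-oxy)-3,7,7-trimethyldodeca-2,8,10-trienoyl]-1,3-oxazolidin-2-one
Product: 15 (4R)-4-benzyl-3-{[(1R,2R,4aR,8aR)-2-(TBS-oxymethyl)-5,5,8a-trimethyl-1,2,4a,5,6,7,8,8a-octahydronaphthalen-1-yl]carbonyl}-1,3-oxazolidin-2-one (trans-fused; acyl group, CH2OTBS group and angular methyl all cis)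
Conditions: Me2AlCl (1.5 equiv), CH2Cl2 (0.01 M), −30 °C → 0 °C
Reagents that add atoms: none
Why: Me2AlCl should convert the imide into the cationic O,O-chelated aluminium complex with an s-cis enoyl unit, which undergoes a concerted but asynchronous intramolecular [4+2] cycloaddition between the C9=C10 dienophile and the C5=C6–C7=C8 diene, forming C8–C9 and C5–C10; the closest known reaction type is the Lewis-acid-promoted intramolecular Diels–Alder reaction of deca-2,7,9-trienoyl oxazolidinones. Ring B is closed by the cycloaddition itself (both new bonds), ring A by the C5–C10 bond with the C1–C4 tether in a chair-like arrangement, the gem-dimethyl group at C4 favouring the folded conformer. The cis relation of the C20 methyl and the C11 carbonyl (C10 versus C9) is transferred from the (E)-dienophile, while the trans ring fusion (H5 anti to C20) and the C8 configuration follow from the endo transition state, in which the chelated carbonyl lies under the (E,E)-diene. The absolute configuration is set by the benzyl group of the (R)-auxiliary, which shields the Cα-Si face so that the diene bonds to the Cα-Re face of C9. The step needs endo over exo selectivity and one π-face: the first is secured by the chelating Lewis acid, the second by the auxiliary, and the regiochemistry is fixed by the tether. The C8 centre is removed later, so only C5, C9 and C10 have to be correct.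

Step 9
Reactants: 15 (4R)-4-benzyl-3-{[(1R,2R,4aR,8aR)-2-(TBS-oxymethyl)-5,5,8a-trimethyl-1,2,4a,5,6,7,8,8a-octahydronaphthalen-1-yl]carbonyl}-1,3-oxazolidin-2-one
Product: 16 [(1R,2R,4aR,8aR)-2-(TBS-oxymethyl)-5,5,8a-trimethyl-1,2,4a,5,6,7,8,8a-octahydronaphthalen-1-yl]methanol
Conditions: LiBH4, MeOH (1 equiv), THF, 0 °C → rt
Reagents that add atoms: none
Why: Hydride attacks the exocyclic imide carbonyl (LiBH4 reductive cleavage of an N-acyl oxazolidinone), releasing the C11 alcohol and the recoverable auxiliary without affecting the stereocentres.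

Step 10
Reactants: 16 [(1R,2R,4aR,8aR)-2-(TBS-oxymethyl)-5,5,8a-trimethyl-1,2,4a,5,6,7,8,8a-octahydronaphthalen-1-yl]methanol
Product: 17 (1R,2R,4aR,8aR)-2-(TBS-oxymethyl)-5,5,8a-trimethyl-1,2,4a,5,6,7,8,8a-octahydronaphthalene-1-carbaldehyde
Conditions: Dess–Martin periodinane, CH2Cl2, 0 °C → rt
Reagents that add atoms: none
Why: Dess–Martin oxidation gives the aldehyde under non-basic conditions, and C9 is not expected to epimerise because its formyl group is already equatorial.

Step 11
Reactants: 17 (1R,2R,4aR,8aR)-2-(TBS-oxymethyl)-5,5,8a-trimethyl-1,2,4a,5,6,7,8,8a-octahydronaphthalene-1-carbaldehyde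
Product: 18 tert-butyl{[(1R,2R,4aR,8aS)-1-ethenyl-5,5,8a-trimethyl-1,2,4a,5,6,7,8,8a-octahydronaphthalen-2-yl]methoxy}dimethylsilane
Conditions: Ph3PCH3Br, KOt-Bu, THF, 0 °C → rt
Reagents that add atoms: methyltriphenylphosphonium bromide, C[P+](c1ccccc1)(c1ccccc1)c1ccccc1.[Br-]
Why: Wittig methylenation of the hindered aldehyde with the unstabilised ylide installs C12, and short exposure at 0 °C limits enolisation at C9.

Step 12
Reactants: 18 tert-butyl{[(1R,2R,4aR,8aS)-1-ethenyl-5,5,8a-trimethyl-1,2,4a,5,6,7,8,8a-octahydronaphthalen-2-yl]methoxy}dimethylsilane; 7 (2E)-3-iodobut-2-en-1-ol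
Product: 20 (5R,8R,9R,10S,13E)-17-(TBS-oxy)labda-6,13-dien-15-ol, via B-alkyl-9-BBN adduct 19 (not isolated)
Conditions: 9-BBN dimer, THF, rt → 50 °C; then 7, PdCl2(dppf), AsPh3, aq. K3PO4, DMF, rt
Reagents that add atoms: none
Why: Selective 9-BBN hydroboration of the vinyl group (the cis-disubstituted ring olefin is far slower) and B-alkyl Suzuki–Miyaura coupling with the (E)-vinyl iodide form C12–C13 and fix the 13E geometry by retention.

Step 13
Reactants: 21 tetradecane-1,14-diol
Product: 22 14-bromotetradecan-1-ol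
Conditions: 48% aq. HBr, toluene, reflux
Reagents that add atoms: hydrobromic acid, Br
Why: Substitution of one protonated hydroxyl by bromide; with a symmetrical α,ω-diol in toluene the reaction should stop largely at the bromo alcohol, which is extracted into the organic phase.

Step 14
Reactants: 22 14-bromotetradecan-1-ol
Product: 23 [(14-bromotetradecyl)oxy](tert-butyl)dimethylsilane
Conditions: TBSCl, imidazole, CH2Cl2, rt
Reagents that add atoms: tert-butyldimethylsilyl chloride, CC(C)(C)[Si](C)(C)Cl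
Why: Standard silylation, giving a hydroxyl protecting group that tolerates Grignard formation.

Step 15
Reactants: 23 [(14-bromotetradecyl)oxy](tert-butyl)dimethylsilane; 24 16-bromohexadecanoic acid
Product: 27 30-(TBS-oxy)triacontanoic acid, via bromomagnesium 16-bromohexadecanoate 25 (not isolated), via alkylmagnesium bromide 26 (not isolated)
Conditions: 23, Mg, THF, 45 °C; separately 24, MeMgBr (1.0 equiv), THF, −20 °C; combine, Li2CuCl4 (5 mol%), −20 °C → rt; aq. citric acid
Reagents that add atoms: none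
Why: Copper-catalysed alkyl–alkyl cross-coupling of the long-chain Grignard reagent with the primary bromide of the pre-formed magnesium carboxylate, which is inert to the Grignard reagent at this temperature, assembles the C30 chain without ester protection.

Step 16
Reactants: 20 (5R,8R,9R,10S,13E)-17-(TBS-oxy)labda-6,13-dien-15-ol; 27 30-(TBS-oxy)triacontanoic acid
Product: 28 (5R,8R,9R,10S,13E)-17-(TBS-oxy)labda-6,13-dien-15-yl 30-(TBS-oxy)triacontanoate
Conditions: DCC, DMAP (cat.), CH2Cl2, rt
Reagents that add atoms: none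
Why: Steglich esterification acylates the unhindered primary allylic alcohol at C15 under neutral conditions that leave both silyl ethers and the olefins intact.

Step 17
Reactants: 28 (5R,8R,9R,10S,13E)-17-(TBS-oxy)labda-6,13-dien-15-yl 30-(TBS-oxy)triacontanoate
Product: 29 (5R,8R,9R,10S,13E)-17-hydroxylabda-6,13-dien-15-yl 30-hydroxytriacontanoate
Conditions: HF·pyridine, pyridine, THF, 0 °C → rt
Reagents that add atoms: none
Why: Buffered HF·pyridine cleaves both primary silyl ethers, while the allylic ester and the olefins are stable to fluoride under these weakly acidic conditions.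

Step 18
Reactants: 29 (5R,8R,9R,10S,13E)-17-hydroxylabda-6,13-dien-15-yl 30-hydroxytriacontanoate
Product: 31 (5R,9S,10R,13E)-17-oxolabda-7,13-dien-15-yl 30-oxotriacontanoate, via β,γ-unsaturated dialdehyde 30 (not isolated)
Conditions: Dess–Martin periodinane, CH2Cl2, rt; then DBU (0.2 equiv), 0 °C
Reagents that add atoms: none
Why: Dess–Martin oxidation converts both primary alcohols into aldehydes, and catalytic DBU then moves the C6=C7 olefin into conjugation with the C17 aldehyde through the dienolate (deprotonation at C8, protonation at C6), which erases the C8 centre and sets the C7=C8 olefin; the hydrogen at C9 is not activated in either isomer.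

Step 19
Reactants: 31 (5R,9S,10R,13E)-17-oxolabda-7,13-dien-15-yl 30-oxotriacontanoate
Product: 32 (5R,9S,10R,13E)-17-hydroxylabda-7,13-dien-15-yl 30-hydroxytriacontanoate (CNP0329077.1)
Conditions: NaBH4, CeCl3·7H2O, MeOH/THF, −20 °C → 0 °C
Reagents that add atoms: none
Why: Luche reduction reduces the enal in 1,2-fashion and the saturated aldehyde to the two primary alcohols, while the ester and the olefins are untouched.

Compound list

1 | but-2-ynoic acid | CC#CC(=O)O | starting material
2 | (2E)-3-iodobut-2-enoic acid | C/C(I)=C\C(=O)O | intermediate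
3 | (4R)-4-benzyl-1,3-oxazolidin-2-one | O=C1N[C@H](Cc2ccccc2)CO1 | starting material
4 | (2E)-3-iodobut-2-enoic pivalic anhydride | C/C(I)=C\C(=O)OC(=O)C(C)(C)C | intermediate (not isolated)
5 | (4R)-4-benzyl-3-[(2E)-3-iodobut-2-enoyl]-1,3-oxazolidin-2-one | O=C1OC[C@@H](Cc2ccccc2)N1C(=O)/C=C(\C)I | intermediate
6 | (2E)-3-iodobut-2-enoic isobutyl carbonic anhydride | C/C(I)=C\C(=O)OC(=O)OCC(C)C | intermediate (not isolated)
7 | (2E)-3-iodobut-2-en-1-ol | C/C(I)=C\CO | intermediate
8 | 2,2-dimethylpent-4-enal | C=CCC(C)(C)C=O | starting material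
9 | triethyl (2E)-4-phosphonobut-2-enoate | CCOC(=O)/C=C/CP(=O)(OCC)OCC | starting material
10 | ethyl (2E,4E)-6,6-dimethylnona-2,4,8-trienoate | C=CCC(C)(C)/C=C/C=C/C(=O)OCC | intermediate
11 | (2E,4E)-6,6-dimethylnona-2,4,8-trien-1-ol | C=CCC(C)(C)/C=C/C=C/CO | intermediate
12 | tert-butyl{[(2E,4E)-6,6-dimethylnona-2,4,8-trien-1-yl]oxy}dimethylsilane | C=CCC(C)(C)/C=C/C=C/CO[Si](C)(C)C(C)(C)C | intermediate
13 | 9-[(5E,7E)-9-(TBS-oxy)-4,4-dimethylnona-5,7-dien-1-yl]-9-borabicyclo[3.3.1]nonane | CC(C)(CCCB1C2CCCC1CCC2)/C=C/C=C/CO[Si](C)(C)C(C)(C)C | intermediate (not isolated)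
14 | (4R)-4-benzyl-3-[(2E,8E,10E)-12-(TBS-oxy)-3,7,7-trimethyldodeca-2,8,10-trienoyl]-1,3-oxazolidin-2-one | O=C1OC[C@@H](Cc2ccccc2)N1C(=O)/C=C(\C)CCCC(C)(C)/C=C/C=C/CO[Si](C)(C)C(C)(C)C | intermediate
15 | (4R)-4-benzyl-3-{[(1R,2R,4aR,8aR)-2-(TBS-oxymethyl)-5,5,8a-trimethyl-1,2,4a,5,6,7,8,8a-octahydronaphthalen-1-yl]carbonyl}-1,3-oxazolidin-2-one | O=C3OC[C@@H](Cc4ccccc4)N3C(=O)[C@@H]1[C@H](CO[Si](C)(C)C(C)(C)C)C=C[C@@H]2C(C)(C)CCC[C@@]12C | intermediate
16 | [(1R,2R,4aR,8aR)-2-(TBS-oxymethyl)-5,5,8a-trimethyl-1,2,4a,5,6,7,8,8a-octahydronaphthalen-1-yl]methanol | OC[C@@H]1[C@H](CO[Si](C)(C)C(C)(C)C)C=C[C@@H]2C(C)(C)CCC[C@@]12C | intermediate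
17 | (1R,2R,4aR,8aR)-2-(TBS-oxymethyl)-5,5,8a-trimethyl-1,2,4a,5,6,7,8,8a-octahydronaphthalene-1-carbaldehyde | O=C[C@@H]1[C@H](CO[Si](C)(C)C(C)(C)C)C=C[C@@H]2C(C)(C)CCC[C@@]12C | intermediate
18 | tert-butyl{[(1R,2R,4aR,8aS)-1-ethenyl-5,5,8a-trimethyl-1,2,4a,5,6,7,8,8a-octahydronaphthalen-2-yl]methoxy}dimethylsilane | C=C[C@@H]1[C@H](CO[Si](C)(C)C(C)(C)C)C=C[C@@H]2C(C)(C)CCC[C@@]12C | intermediate
19 | 9-{2-[(1R,2R,4aR,8aS)-2-(TBS-oxymethyl)-5,5,8a-trimethyl-1,2,4a,5,6,7,8,8a-octahydronaphthalen-1-yl]ethyl}-9-borabicyclo[3.3.1]nonane | B1(C2CCCC1CCC2)CC[C@@H]3[C@H](CO[Si](C)(C)C(C)(C)C)C=C[C@@H]4C(C)(C)CCC[C@@]34C | intermediate (not isolated)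
20 | (5R,8R,9R,10S,13E)-17-(TBS-oxy)labda-6,13-dien-15-ol | C/C(=C\CO)CC[C@@H]1[C@H](CO[Si](C)(C)C(C)(C)C)C=C[C@@H]2C(C)(C)CCC[C@@]12C | intermediate
21 | tetradecane-1,14-diol | OCCCCCCCCCCCCCCO | starting material
22 | 14-bromotetradecan-1-ol | OCCCCCCCCCCCCCCBr | intermediate
23 | [(14-bromotetradecyl)oxy](tert-butyl)dimethylsilane | CC(C)(C)[Si](C)(C)OCCCCCCCCCCCCCCBr | intermediate
24 | 16-bromohexadecanoic acid | OC(=O)CCCCCCCCCCCCCCCBr | starting material
25 | bromomagnesium 16-bromohexadecanoate | Br[Mg]OC(=O)CCCCCCCCCCCCCCCBr | intermediate (not isolated)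
26 | [14-(TBS-oxy)tetradecyl]magnesium bromide | CC(C)(C)[Si](C)(C)OCCCCCCCCCCCCCC[Mg]Br | intermediate (not isolated)
27 | 30-(TBS-oxy)triacontanoic acid | OC(=O)CCCCCCCCCCCCCCCCCCCCCCCCCCCCCO[Si](C)(C)C(C)(C)C | intermediate
28 | (5R,8R,9R,10S,13E)-17-(TBS-oxy)labda-6,13-dien-15-yl 30-(TBS-oxy)triacontanoate | C/C(=C\COC(=O)CCCCCCCCCCCCCCCCCCCCCCCCCCCCCO[Si](C)(C)C(C)(C)C)CC[C@@H]1[C@H](CO[Si](C)(C)C(C)(C)C)C=C[C@@H]2C(C)(C)CCC[C@@]12C | intermediate
29 | (5R,8R,9R,10S,13E)-17-hydroxylabda-6,13-dien-15-yl 30-hydroxytriacontanoate | C/C(=C\COC(=O)CCCCCCCCCCCCCCCCCCCCCCCCCCCCCO)CC[C@@H]1[C@H](CO)C=C[C@@H]2C(C)(C)CCC[C@@]12C | intermediate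
30 | (5R,8R,9R,10S,13E)-17-oxolabda-6,13-dien-15-yl 30-oxotriacontanoate | C/C(=C\COC(=O)CCCCCCCCCCCCCCCCCCCCCCCCCCCCC=O)CC[C@@H]1[C@H](C=O)C=C[C@@H]2C(C)(C)CCC[C@@]12C | intermediate (not isolated)
31 | (5R,9S,10R,13E)-17-oxolabda-7,13-dien-15-yl 30-oxotriacontanoate | C/C(=C\COC(=O)CCCCCCCCCCCCCCCCCCCCCCCCCCCCC=O)CC[C@@H]1C(C=O)=CC[C@@H]2C(C)(C)CCC[C@@]12C | intermediate
32 | (5R,9S,10R,13E)-17-hydroxylabda-7,13-dien-15-yl 30-hydroxytriacontanoate | C/C(=C\COC(=O)CCCCCCCCCCCCCCCCCCCCCCCCCCCCCO)CC[C@@H]1C(CO)=CC[C@@H]2C(C)(C)CCC[C@@]12C | target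

Total step count: 19.
Longest linear sequence: 13 steps (steps 4–12 and 16–19, from aldehyde 8 to 32).

Steps most likely to fail

Step 8. What may go wrong: slow cycloaddition, because the C5–C10 bond joins a quaternary centre to a neopentylic carbon; erosion of endo selectivity by the developing 1,3-diaxial interaction between C20 and the axial C4 methyl; or ionisation of the dienylic silyl ether by the Lewis acid. The fallback replaces auxiliary and Lewis acid by iminium catalysis. Setting out from 12, hydroboration to 13 and coupling with alcohol 7 under the conditions of step 12 would give (2E,8E,10E)-12-(TBS-oxy)-3,7,7-trimethyldodeca-2,8,10-trien-1-ol F1. MnO2 in CH2Cl2 would oxidise it to (2E,8E,10E)-12-(TBS-oxy)-3,7,7-trimethyldodeca-2,8,10-trienal F2. With (2R,5R)-5-benzyl-2-tert-butyl-3-methylimidazolidin-4-one trifluoroacetate (20 mol%, MeCN/H2O, rt), whose benzyl group covers the Cα-Si face of the (E)-iminium ion, an endo-selective organocatalytic intramolecular Diels–Alder reaction should deliver aldehyde 17 directly. The route is rejoined at 17, and steps 9 and 10 are not needed.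

Step 7. What may go wrong: hydrolysis of the imide, or addition–elimination of hydroxide at the β-iodo enoyl carbon, under the aqueous basic coupling conditions in competition with transmetalation. The fallback is a base-free Negishi coupling. From 12, hydroboration with 9-BBN (to 13) and oxidative work-up (NaOH, H2O2) would give (5E,7E)-9-(TBS-oxy)-4,4-dimethylnona-5,7-dien-1-ol F3. Iodination (I2, PPh3, imidazole) would give tert-butyl{[(2E,4E)-9-iodo-6,6-dimethylnona-2,4-dien-1-yl]oxy}dimethylsilane F4, and zinc insertion (Zn dust, LiCl, THF) the alkylzinc iodide F5. Coupling of F5 with 5 under Pd(PPh3)4 catalysis in THF at rt would return to 14.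

Step 9. What may go wrong: hydride attack at the ring (carbamate) carbonyl with opening of the auxiliary, because the exocyclic carbonyl sits between C8 and the quaternary C10. The fallback goes through a thioester and a Fukuyama reduction. From 15, LiSEt (EtSH, n-BuLi, THF, 0 °C) would give S-ethyl (1R,2R,4aR,8aR)-2-(TBS-oxymethyl)-5,5,8a-trimethyl-1,2,4a,5,6,7,8,8a-octahydronaphthalene-1-carbothioate F6 with release of the auxiliary. Et3SiH with Pd/C in acetone at rt would then reduce F6 directly to aldehyde 17, rejoining the route at 17 without step 10.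

Further compounds

F1 | step 8 | (2E,8E,10E)-12-(TBS-oxy)-3,7,7-trimethyldodeca-2,8,10-trien-1-ol | C/C(=C\CO)CCCC(C)(C)/C=C/C=C/CO[Si](C)(C)C(C)(C)C
F2 | step 8 | (2E,8E,10E)-12-(TBS-oxy)-3,7,7-trimethyldodeca-2,8,10-trienal | C/C(=C\C=O)CCCC(C)(C)/C=C/C=C/CO[Si](C)(C)C(C)(C)C
F3 | step 7 | (5E,7E)-9-(TBS-oxy)-4,4-dimethylnona-5,7-dien-1-ol | OCCCC(C)(C)/C=C/C=C/CO[Si](C)(C)C(C)(C)C
F4 | step 7 | tert-butyl{[(2E,4E)-9-iodo-6,6-dimethylnona-2,4-dien-1-yl]oxy}dimethylsilane | ICCCC(C)(C)/C=C/C=C/CO[Si](C)(C)C(C)(C)C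
F5 | step 7 | [(5E,7E)-9-(TBS-oxy)-4,4-dimethylnona-5,7-dien-1-yl]zinc iodide | I[Zn]CCCC(C)(C)/C=C/C=C/CO[Si](C)(C)C(C)(C)C
F6 | step 9 | S-ethyl (1R,2R,4aR,8aR)-2-(TBS-oxymethyl)-5,5,8a-trimethyl-1,2,4a,5,6,7,8,8a-octahydronaphthalene-1-carbothioate | CCSC(=O)[C@@H]1[C@H](CO[Si](C)(C)C(C)(C)C)C=C[C@@H]2C(C)(C)CCC[C@@]12C
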